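The oxolane (O1, C2 with ring A, C3 with C9H2OH, C4 with the C7' aroyl group of ring B, C5) is disconnected at C2–C3. The C7' ketone and the C9 alcohol, being 1,4-related, are masked as a γ-lactone (C9 carbonyl, oxygen on C7'). The key step exploits the C2–H bond, a benzylic ether C–H flanked by O1 and the electron-rich ring A: a rhodium carbene at C3 of a trans-4,5-disubstituted α-diazolactone carrying the ring A benzyl ether inserts into it, closing the oxolane as a cis-fused furofuranone and relaying the aldol-derived C4 configuration to C3. Lactone reduction, C7' oxidation and thermodynamic adjustment of C4 and C2 complete the route.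

Key step: step 10

Assumption: the kinetic insertion is taken to place ring A on the concave face of the bicycle (C2 aryl cis to C9), the usual outcome for diazolactones of this type; C2 is therefore reset by acid equilibration at the monocyclic stage (step 13), so either C2 epimer from step 10 leads to the target.

Abbreviation: Ar* = 4-[(tert-butyldimethylsilyl)oxy]-3,5-dimethoxyphenyl. Oxolane numbering is that of the first paragraph.

Step 1
Reactants: 1 syringaldehyde (4-hydroxy-3,5-dimethoxybenzaldehyde)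
Product: 2 4-[(tert-butyldimethylsilyl)oxy]-3,5-dimethoxybenzaldehyde
Conditions: TBSCl, imidazole, DMF, rt
Reagents that add atoms: tert-butyldimethylsilyl chloride, CC(C)(C)[Si](C)(C)Cl
Why: Imidazole-promoted silyl ether formation caps the only acidic OH and leaves the aldehyde untouched.

Step 2
Reactants: 3 (4S)-4-benzyl-1,3-oxazolidin-2-one; 4 methyl 4-chloro-4-oxobutanoate
Product: 5 methyl 4-[(4S)-4-benzyl-2-oxo-1,3-oxazolidin-3-yl]-4-oxobutanoate
Conditions: n-BuLi, THF, −78 °C; then 4, −78 to 0 °C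
Reagents that add atoms: none
Why: N-acylation of the lithiated oxazolidinone by the acid chloride (imide formation) is much faster than attack on the methyl ester and does not involve the auxiliary stereocentre.

Step 3
Reactants: 5 methyl 4-[(4S)-4-benzyl-2-oxo-1,3-oxazolidin-3-yl]-4-oxobutanoate; 2 4-[(tert-butyldimethylsilyl)oxy]-3,5-dimethoxybenzaldehyde
Product: 7 (4S)-4-benzyl-3-{[(2S,3S)-2-Ar*-5-oxooxolan-3-yl]carbonyl}-1,3-oxazolidin-2-one (trans lactone), via syn-aldol adduct 6 (not isolated)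
Conditions: Bu2BOTf, i-Pr2NEt, CH2Cl2, 0 °C; 2, −78 to 0 °C; pH 7 buffer, MeOH, H2O2; then PPTS (cat.), toluene, 60 °C
Reagents that add atoms: none
Why: Evans syn-aldol reaction, in which the Z-boron enolate formed only at the imide α-carbon adds to 2 through a Zimmerman–Traxler chair on the face away from the benzyl group, setting the future C4 (S here) and C7' (S) syn; acid-catalysed lactonization of the γ-hydroxy ester then gives the trans lactone.

Step 4
Reactants: 7 (4S)-4-benzyl-3-{[(2S,3S)-2-Ar*-5-oxooxolan-3-yl]carbonyl}-1,3-oxazolidin-2-one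
Product: 8 (2S,3S)-2-Ar*-5-oxooxolane-3-carboxylic acid
Conditions: LiOH, H2O2, THF/H2O, 0 °C; Na2SO3; HCl to pH 3
Reagents that add atoms: hydrogen peroxide (as LiOOH), OO
Why: Hydroperoxide cleavage of the exocyclic imide carbonyl frees the acid without touching the α-centre, any opened lactone re-closes on acidification because only the γ-lactone can form, and the auxiliary 3 is recovered.

Step 5
Reactants: 8 (2S,3S)-2-Ar*-5-oxooxolane-3-carboxylic acid
Product: 9 (4R,5S)-5-Ar*-4-(hydroxymethyl)oxolan-2-one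
Conditions: BH3·SMe2, THF, 0 °C to rt; MeOH quench
Reagents that add atoms: none
Why: Chemoselective borane reduction of a carboxylic acid (through the acyloxyborane) in the presence of a lactone gives the primary alcohol with no stereocentre affected.

Step 6
Reactants: 2 4-[(tert-butyldimethylsilyl)oxy]-3,5-dimethoxybenzaldehyde
Product: 10 {4-[(tert-butyldimethylsilyl)oxy]-3,5-dimethoxyphenyl}methanol
Conditions: NaBH4, MeOH, 0 °C
Reagents that add atoms: none
Why: Borohydride reduction of the aryl aldehyde gives the ring A benzyl alcohol and leaves the hindered aryl silyl ether intact.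

Step 7
Reactants: 10 {4-[(tert-butyldimethylsilyl)oxy]-3,5-dimethoxyphenyl}methanol
Product: 11 4-[(tert-butyldimethylsilyl)oxy]-3,5-dimethoxybenzyl 2,2,2-trichloroacetimidate
Conditions: Cl3CCN, DBU (cat.), CH2Cl2, 0 °C; used crude
Reagents that add atoms: trichloroacetonitrile, N#CC(Cl)(Cl)Cl
Why: Base-catalysed addition of the alcohol to trichloroacetonitrile (imidate formation) gives a benzyl donor that is activated by mild acid.

Step 8
Reactants: 9 (4R,5S)-5-Ar*-4-(hydroxymethyl)oxolan-2-one; 11 4-[(tert-butyldimethylsilyl)oxy]-3,5-dimethoxybenzyl 2,2,2-trichloroacetimidate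
Product: 12 (4R,5S)-5-Ar*-4-{[(Ar*)methoxy]methyl}oxolan-2-one
Conditions: CSA (cat.), CH2Cl2, 0 °C to rt
Reagents that add atoms: none
Why: Acid-catalysed O-benzylation with a trichloroacetimidate, in which the stabilized benzyl cation is captured by the primary alcohol, avoids the basic conditions that would translactonize 9.

Step 9
Reactants: 12 (4R,5S)-5-Ar*-4-{[(Ar*)methoxy]methyl}oxolan-2-one; 13 4-acetamidobenzenesulfonyl azide
Product: 15 (4R,5S)-3-diazo-5-Ar*-4-{[(Ar*)methoxy]methyl}oxolan-2-one, via trifluoroacetyl lactone 14 (not isolated)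
Conditions: LiN(SiMe3)2, THF, −78 °C; CF3CO2CH2CF3; 5% aq. HCl wash; then 13, Et3N, MeCN, rt
Reagents that add atoms: 4-acetamidobenzenesulfonyl azide (13), CC(=O)Nc1ccc(cc1)S(=O)(=O)N=[N+]=[N-]
Why: Detrifluoroacetylative Regitz diazo transfer, in which Claisen-type trifluoroacetylation of the lactone enolate activates C3 so that the sulfonyl azide delivers N2 while the acyl group leaves as the N-acylsulfonamide; C4 and C5 are untouched.

Step 10
Reactants: 15 (4R,5S)-3-diazo-5-Ar*-4-{[(Ar*)methoxy]methyl}oxolan-2-one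
Product: 16 (3S,3aR,6R,6aS)-3,6-bis(Ar*)tetrahydro-1H,3H-furo[3,4-c]furan-1-one, the cis-fused 4,8-diaryl-3,7-dioxabicyclo[3.3.0]octan-2-one with ring B exo and ring A endo (cis to C9)
Conditions: Rh2(OAc)4 (dirhodium tetraacetate, divalent rhodium, 2 mol %), CH2Cl2, rt, slow addition of 15
Reagents that add atoms: none
Why: Rh2(OAc)4 decomposes the diazo group with loss of N2 to an electrophilic carbene at C3, which inserts into the C2–H bond through a concerted three-centre, hydride-transfer-like transition state whose positive charge at C2 is stabilized by the O1 lone pair and ring A. This is the established intramolecular 1,5 carbene C–H insertion of α-diazo-γ-butyrolactones into benzylic ether C–H bonds. The oxolane closes by C2–C3 bond formation through the five-membered array C3–C4–C5–O1–C2, and this can only give the cis-fused bicycle, so the aldol-derived C4 dictates C3 (C9 cis to C7'). C2 is set by the insertion geometry, in which ring A points away from the acetate ligands and should end on the concave face, cis to C9; this centre is not relied upon because step 13 equilibrates it. The step needs site selectivity for C2–H over 1,2-hydride migration from C4 (butenolide) and over carbene dimerization. That is secured by the double activation of the C2–H bonds (α-oxygen and electron-rich benzylic), the five-membered closure, and slow addition at high dilution.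

Step 11
Reactants: 16 (3S,3aR,6R,6aS)-3,6-bis(Ar*)tetrahydro-1H,3H-furo[3,4-c]furan-1-one
Product: 17 (S)-Ar*[(3R,4R,5R)-5-Ar*-4-(hydroxymethyl)oxolan-3-yl]methanol (all-cis oxolane)
Conditions: LiAlH4, THF, 0 °C; Na2SO4·10H2O quench
Reagents that add atoms: none
Why: Hydride reduction of the lactone to the 1,4-diol unmasks C9H2OH and the benzylic C7' alcohol without touching the ring stereocentres, and the doubly ortho-flanked aryl silyl ethers should survive at 0 °C.

Step 12
Reactants: 17 (S)-Ar*[(3R,4R,5R)-5-Ar*-4-(hydroxymethyl)oxolan-3-yl]methanol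
Product: 19 Ar*[(3S,4R,5R)-5-Ar*-4-(hydroxymethyl)oxolan-3-yl]methanone (C3/C4 trans, C2/C3 cis), via all-cis ketone 18 (not isolated)
Conditions: MnO2, CH2Cl2, rt; filter (Celite); then DBU, rt
Reagents that add atoms: none
Why: MnO2 oxidizes only the benzylic C7' alcohol, and DBU then epimerizes C4 through the ketone enolate to the less congested 3,4-trans isomer (thermodynamic epimerization); β-elimination of O1 is disfavoured because the C5–O1 bond lies in the ring plane.

Step 13
Reactants: 19 Ar*[(3S,4R,5R)-5-Ar*-4-(hydroxymethyl)oxolan-3-yl]methanone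
Product: 20 Ar*[(3S,4R,5S)-5-Ar*-4-(hydroxymethyl)oxolan-3-yl]methanone (all-trans)
Conditions: BF3·OEt2 (0.3 equiv), CH2Cl2, −20 to 0 °C
Reagents that add atoms: none
Why: Lewis-acid epimerization of a 2-aryloxolane, in which BF3 reversibly ionizes the C2–O1 bond to the benzylic cation stabilized by the 4-silyloxy-3,5-dimethoxyphenyl ring and re-closure under thermodynamic control places ring A trans to C3.

Step 14
Reactants: 20 Ar*[(3S,4R,5S)-5-Ar*-4-(hydroxymethyl)oxolan-3-yl]methanone
Product: 21 (4-hydroxy-3,5-dimethoxyphenyl)[(3S,4R,5S)-5-(4-hydroxy-3,5-dimethoxyphenyl)-4-(hydroxymethyl)oxolan-3-yl]methanone (CID53356211)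
Conditions: Bu4NF, AcOH, THF, 0 °C
Reagents that add atoms: none
Why: Fluoride cleavage of both aryl silyl ethers, buffered with AcOH so that the enolizable C4 centre and the phenoxides do not see strong base, liberates the target.

Compound list
1 | syringaldehyde | COc1cc(C=O)cc(OC)c1O | starting material
2 | 4-[(tert-butyldimethylsilyl)oxy]-3,5-dimethoxybenzaldehyde | COc1cc(C=O)cc(OC)c1O[Si](C)(C)C(C)(C)C | intermediate
3 | (4S)-4-benzyl-1,3-oxazolidin-2-one | O=C1N[C@@H](Cc2ccccc2)CO1 | starting material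
4 | methyl 4-chloro-4-oxobutanoate | COC(=O)CCC(Cl)=O | starting material
5 | methyl 4-[(4S)-4-benzyl-2-oxo-1,3-oxazolidin-3-yl]-4-oxobutanoate | COC(=O)CCC(=O)N1[C@@H](Cc2ccccc2)COC1=O | intermediate
6 | methyl (3S,4S)-3-{[(4S)-4-benzyl-2-oxo-1,3-oxazolidin-3-yl]carbonyl}-4-Ar*-4-hydroxybutanoate (syn-aldol adduct) | COC(=O)C[C@H](C(=O)N1[C@@H](Cc2ccccc2)COC1=O)[C@H](O)c1cc(OC)c(O[Si](C)(C)C(C)(C)C)c(OC)c1 | intermediate (not isolated)
7 | (4S)-4-benzyl-3-{[(2S,3S)-2-Ar*-5-oxooxolan-3-yl]carbonyl}-1,3-oxazolidin-2-one | O=C1C[C@H](C(=O)N2[C@@H](Cc3ccccc3)COC2=O)[C@@H](c2cc(OC)c(O[Si](C)(C)C(C)(C)C)c(OC)c2)O1 | intermediate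
8 | (2S,3S)-2-Ar*-5-oxooxolane-3-carboxylic acid | O=C1C[C@H](C(=O)O)[C@@H](c2cc(OC)c(O[Si](C)(C)C(C)(C)C)c(OC)c2)O1 | intermediate
9 | (4R,5S)-5-Ar*-4-(hydroxymethyl)oxolan-2-one | O=C1C[C@H](CO)[C@@H](c2cc(OC)c(O[Si](C)(C)C(C)(C)C)c(OC)c2)O1 | intermediate
10 | {4-[(tert-butyldimethylsilyl)oxy]-3,5-dimethoxyphenyl}methanol | COc1cc(CO)cc(OC)c1O[Si](C)(C)C(C)(C)C | intermediate
11 | 4-[(tert-butyldimethylsilyl)oxy]-3,5-dimethoxybenzyl 2,2,2-trichloroacetimidate | COc1cc(COC(=N)C(Cl)(Cl)Cl)cc(OC)c1O[Si](C)(C)C(C)(C)C | intermediate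
12 | (4R,5S)-5-Ar*-4-{[(Ar*)methoxy]methyl}oxolan-2-one | O=C1C[C@H](COCc2cc(OC)c(O[Si](C)(C)C(C)(C)C)c(OC)c2)[C@@H](c2cc(OC)c(O[Si](C)(C)C(C)(C)C)c(OC)c2)O1 | intermediate
13 | 4-acetamidobenzenesulfonyl azide | CC(=O)Nc1ccc(cc1)S(=O)(=O)N=[N+]=[N-] | starting material
14 | (4R,5S)-5-Ar*-4-{[(Ar*)methoxy]methyl}-3-(trifluoroacetyl)oxolan-2-one (C3 unassigned, enolizable) | O=C1C(C(=O)C(F)(F)F)[C@H](COCc2cc(OC)c(O[Si](C)(C)C(C)(C)C)c(OC)c2)[C@@H](c2cc(OC)c(O[Si](C)(C)C(C)(C)C)c(OC)c2)O1 | intermediate (not isolated)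
15 | (4R,5S)-3-diazo-5-Ar*-4-{[(Ar*)methoxy]methyl}oxolan-2-one | [N-]=[N+]=C1C(=O)O[C@H](c2cc(OC)c(O[Si](C)(C)C(C)(C)C)c(OC)c2)[C@H]1COCc1cc(OC)c(O[Si](C)(C)C(C)(C)C)c(OC)c1 | intermediate (key-step precursor)
16 | (3S,3aR,6R,6aS)-3,6-bis(Ar*)tetrahydro-1H,3H-furo[3,4-c]furan-1-one | COc1cc([C@@H]2OC[C@H]3[C@@H]2C(=O)O[C@@H]3c2cc(OC)c(O[Si](C)(C)C(C)(C)C)c(OC)c2)cc(OC)c1O[Si](C)(C)C(C)(C)C | intermediate (key-step product)
17 | (S)-Ar*[(3R,4R,5R)-5-Ar*-4-(hydroxymethyl)oxolan-3-yl]methanol | COc1cc([C@@H]2OC[C@H]([C@H](O)c3cc(OC)c(O[Si](C)(C)C(C)(C)C)c(OC)c3)[C@@H]2CO)cc(OC)c1O[Si](C)(C)C(C)(C)C | intermediate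
18 | Ar*[(3R,4R,5R)-5-Ar*-4-(hydroxymethyl)oxolan-3-yl]methanone (all-cis) | COc1cc([C@@H]2OC[C@H](C(=O)c3cc(OC)c(O[Si](C)(C)C(C)(C)C)c(OC)c3)[C@@H]2CO)cc(OC)c1O[Si](C)(C)C(C)(C)C | intermediate (not isolated)
19 | Ar*[(3S,4R,5R)-5-Ar*-4-(hydroxymethyl)oxolan-3-yl]methanone | COc1cc([C@@H]2OC[C@@H](C(=O)c3cc(OC)c(O[Si](C)(C)C(C)(C)C)c(OC)c3)[C@@H]2CO)cc(OC)c1O[Si](C)(C)C(C)(C)C | intermediate
20 | Ar*[(3S,4R,5S)-5-Ar*-4-(hydroxymethyl)oxolan-3-yl]methanone (all-trans) | COc1cc([C@H]2OC[C@@H](C(=O)c3cc(OC)c(O[Si](C)(C)C(C)(C)C)c(OC)c3)[C@@H]2CO)cc(OC)c1O[Si](C)(C)C(C)(C)C | intermediate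
21 | (4-hydroxy-3,5-dimethoxyphenyl)[(3S,4R,5S)-5-(4-hydroxy-3,5-dimethoxyphenyl)-4-(hydroxymethyl)oxolan-3-yl]methanone | COc1cc(C(=O)[C@@H]2CO[C@H](c3cc(OC)c(O)c(OC)c3)[C@H]2CO)cc(OC)c1O | target

Total step count: 14. Longest linear sequence: 11 steps (steps 1, 3, 4, 5, 8, 9, 10, 11, 12, 13, 14, from syringaldehyde).

Steps most likely to fail

Step 10. The carbene may be diverted before it reaches C2–H, by 1,2-hydride migration from C4 to a butenolide or by dimerization. Fallback, setting out from 9 and 2 and returning at 16: the same C2–C3 bond is closed by a polar reaction. Aldehyde 2 is converted with HC(OMe)3 and catalytic PPTS into 4-[(tert-butyldimethylsilyl)oxy]-3,5-dimethoxybenzaldehyde dimethyl acetal F1. Acetal exchange of F1 with alcohol 9 (PPTS, toluene, removal of methanol) gives the mixed methyl acetal of lactone 9 F2. LiN(SiMe3)2 and Me3SiCl turn F2 into the lactone trimethylsilyl ketene acetal F3. Catalytic Me3SiOTf at −78 °C then ionizes the acetal to the C2 oxocarbenium ion, which C3 captures in a Mukaiyama-type aldol closure. For the same geometric reason as in step 10, this can only give the cis-fused bicycle 16.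

Step 13. Re-closure of the C2 cation may be incomplete or lose out to capture by ring B (Friedel–Crafts cyclization) or to proton loss giving a styrene. Fallback, setting out from 19 and returning at 21: the order is reversed and the mechanism changed. Bu4NF/AcOH first removes both silyl groups from 19 to give the C2 epimer of the target F4. F4 is then equilibrated with K2CO3 in dioxane/H2O at 60 °C under argon. The ring A phenoxide opens C2–O1 to a neutral para-quinone methide, which the C5 alkoxide re-adds to (retro-oxa-Michael then oxa-Michael) to give the all-trans oxolane 21. The quinone methide is too weak an electrophile for Friedel–Crafts capture.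

Step 8. The very electron-rich imidate may rearrange to the trichloroacetamide or alkylate itself before the alcohol captures it, and acid may translactonize 9. Fallback, setting out from 9 and 2 and returning at 12: reductive etherification. Alcohol 9 is silylated (Me3SiCl, Et3N) to the trimethylsilyl ether of lactone 9 F5. F5 is treated with aldehyde 2, Et3SiH and catalytic Me3SiOTf at −78 °C; the oxocarbenium ion formed from 2 and the silyl ether is reduced by the silane to benzyl ether 12. This also makes steps 6 and 7 unnecessary.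

Further compounds
F1 | step 10 | 4-[(tert-butyldimethylsilyl)oxy]-3,5-dimethoxybenzaldehyde dimethyl acetal | COC(OC)c1cc(OC)c(O[Si](C)(C)C(C)(C)C)c(OC)c1
F2 | step 10 | mixed methyl acetal of lactone 9, (4R,5S)-5-Ar*-4-({[Ar*](methoxy)methoxy}methyl)oxolan-2-one (acetal carbon unassigned) | O=C1C[C@H](COC(OC)c2cc(OC)c(O[Si](C)(C)C(C)(C)C)c(OC)c2)[C@@H](c2cc(OC)c(O[Si](C)(C)C(C)(C)C)c(OC)c2)O1
F3 | step 10 | lactone trimethylsilyl ketene acetal, (2S,3R)-2-Ar*-3-({[Ar*](methoxy)methoxy}methyl)-5-[(trimethylsilyl)oxy]-2,3-dihydrofuran | C[Si](C)(C)OC1=C[C@H](COC(OC)c2cc(OC)c(O[Si](C)(C)C(C)(C)C)c(OC)c2)[C@@H](c2cc(OC)c(O[Si](C)(C)C(C)(C)C)c(OC)c2)O1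
F4 | step 13 | C2 epimer of the target, (4-hydroxy-3,5-dimethoxyphenyl)[(3S,4R,5R)-5-(4-hydroxy-3,5-dimethoxyphenyl)-4-(hydroxymethyl)oxolan-3-yl]methanone | COc1cc([C@@H]2OC[C@@H](C(=O)c3cc(OC)c(O)c(OC)c3)[C@@H]2CO)cc(OC)c1O
F5 | step 8 | trimethylsilyl ether of lactone 9, (4R,5S)-5-Ar*-4-{[(trimethylsilyl)oxy]methyl}oxolan-2-one | O=C1C[C@H](CO[Si](C)(C)C)[C@@H](c2cc(OC)c(O[Si](C)(C)C(C)(C)C)c(OC)c2)O1
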